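## Retrosynthetic overview

- The target is a 1‑aryltetralin, (1S,2R,3R), with CH2OAc on C‑2 and a free CH2OH on C‑3. Enabling feature: C‑1 is doubly benzylic, and O‑4' of the pendant ring and the C‑6 methoxy group each lie para to the ring carbon bonded to C‑1, so C‑1 can act as an aldehyde‑level carbon that is arylated twice. The only free alcohol oxygen (on the C‑3 CH2) can form a five‑membered ring O–CH2–C‑3–C‑2–C‑1, so this aldehyde is carried as a lactol while the C‑2 CH2OH already bears its acetate.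
- Key disconnection C‑1–C‑1' (pendant ring): ipso‑arylation of the lactol‑derived oxocarbenium ion by an aryltrifluoroborate. In the same flask the 2‑aryltetrahydrofuran opens at its benzylic C–O bond and ring A closes C‑1–C‑8a, which forms the carbocycle, sets C‑1 and releases the C‑3 CH2OH.
- Lactol diacetate ⇐ 2‑benzyl‑3‑vinylbutane‑1,4‑diol (vinyl = masked C‑1) ⇐ trans‑3‑benzyl‑4‑vinyl‑γ‑butyrolactone ⇐ enolate benzylation of (S)‑4‑vinyl‑γ‑butyrolactone ⇐ Rh‑catalysed asymmetric vinyl addition to furan‑2(5H)‑one.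
- Ring order: butyrolactone (from the furanone, opened in step 4), temporary tetrahydrofuran lactol (step 5), carbocycle of the tetralin last (step 8). One catalyst‑set stereocentre (C‑2) relays C‑3 (alkylation) and C‑1 (cyclisation).

Key step: step 8

Assumption: the acetal carbon of 10, 11 and 15 and the carbinol carbon of 8 form as epimer mixtures and are written without configuration; this carbon becomes the cationic C‑1 in step 8, so its configuration is irrelevant. Trans on the lactone ring of 6 corresponds to cis on the tetrahydrofuran ring of 10, 11 and 15 (different ring atoms) and to 2,3‑trans on the tetralin.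

## Route

Step 1
Reactants: 1 furan‑2(5H)‑one; 2 potassium vinyltrifluoroborate
Product: 3 (4S)‑4‑vinyldihydrofuran‑2(3H)‑one
Conditions: [Rh(cod)2]BF4 (3 mol %), (S)‑BINAP (3.3 mol %), 2 (2 equiv), toluene/H2O 10:1, 100 °C
Reagents that add atoms: none
Why: Hayashi–Miyaura rhodium‑catalysed asymmetric 1,4‑addition of an alkenylborate to an α,β‑unsaturated lactone should transfer the vinyl group to C‑4, the face selection of the (S)‑BINAP–Rh complex setting the single catalyst‑derived stereocentre (the future C‑2 of the tetralin), with the antipodal ligand used if the sense of induction proves opposite to the usual model.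

Step 2
Reactants: 4 4‑(benzyloxy)‑3‑methoxybenzyl alcohol
Product: 5 4‑(benzyloxy)‑3‑methoxybenzyl bromide
Conditions: PBr3 (0.4 equiv), Et2O, 0 °C
Reagents that add atoms: phosphorus tribromide, BrP(Br)Br
Why: Standard bromination of an electron‑rich benzylic alcohol with PBr3 (SN2 displacement of the bromophosphite).

Step 3
Reactants: 3 (4S)‑4‑vinyldihydrofuran‑2(3H)‑one; 5 4‑(benzyloxy)‑3‑methoxybenzyl bromide
Product: 6 (3R,4R)‑3‑[4‑(benzyloxy)‑3‑methoxybenzyl]‑4‑vinyldihydrofuran‑2(3H)‑one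
Conditions: LDA (commercial solution, 1.05 equiv), THF, −78 °C; then 5, −78 → −30 °C
Reagents that add atoms: none
Why: Kinetic lithium enolate alkylation of a β‑substituted γ‑butyrolactone, in which the benzylic bromide should approach the enolate face anti to the C‑4 vinyl group and so set the new C‑3 centre trans (the future C‑3 of the tetralin).

Step 4
Reactants: 6 (3R,4R)‑3‑[4‑(benzyloxy)‑3‑methoxybenzyl]‑4‑vinyldihydrofuran‑2(3H)‑one
Product: 7 (2R,3R)‑2‑[4‑(benzyloxy)‑3‑methoxybenzyl]‑3‑vinylbutane‑1,4‑diol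
Conditions: LiAlH4, THF, 0 °C → rt; aqueous NaOH work‑up
Reagents that add atoms: none
Why: LiAlH4 reduction of the lactone to the 1,4‑diol touches neither stereocentre nor the vinyl and benzyl ether groups.

Step 5
Reactants: 7 (2R,3R)‑2‑[4‑(benzyloxy)‑3‑methoxybenzyl]‑3‑vinylbutane‑1,4‑diol
Product: 10 (3R,4R)‑4‑[4‑(benzyloxy)‑3‑methoxybenzyl]‑3‑(hydroxymethyl)tetrahydrofuran‑2‑ol (anomer mixture), via vicinal diol 8 (not isolated), via open‑chain hydroxy aldehyde 9 (not isolated)
Conditions: OsO4 (2 mol %), NaIO4 (4 equiv), 2,6‑lutidine (2 equiv), dioxane/H2O 3:1, rt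
Reagents that add atoms: osmium tetroxide, O=[Os](=O)(=O)=O (catalytic, carries the oxygen); sodium periodate, [Na+].[O-]I(=O)(=O)=O (stoichiometric oxygen source)
Why: Lemieux–Johnson oxidative cleavage turns the vinyl group into the aldehyde that becomes C‑1, and this aldehyde can close a five‑membered lactol only onto the γ‑hydroxyl (the future C‑3 CH2OH), which leaves the β‑hydroxyl free and so tells the two primary alcohols apart.

Step 6
Reactants: 10 (3R,4R)‑4‑[4‑(benzyloxy)‑3‑methoxybenzyl]‑3‑(hydroxymethyl)tetrahydrofuran‑2‑ol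
Product: 11 [(3R,4R)‑2‑acetoxy‑4‑[4‑(benzyloxy)‑3‑methoxybenzyl]tetrahydrofuran‑3‑yl]methyl acetate (anomer mixture)
Conditions: Ac2O (3 equiv), pyridine, DMAP (cat.), CH2Cl2, 0 °C → rt
Reagents that add atoms: acetic anhydride, CC(=O)OC(C)=O
Why: Pyridine/DMAP acylation esterifies the one free primary alcohol (this is the acetate of the target) and the anomeric hydroxyl (the leaving group for step 8).

Step 7
Reactants: 12 [4‑(benzyloxy)‑3‑methoxyphenyl]boronic acid
Product: 13 potassium [4‑(benzyloxy)‑3‑methoxyphenyl]trifluoroborate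
Conditions: KHF2 (3 equiv), MeOH/H2O, rt
Reagents that add atoms: potassium hydrogen difluoride, [K+].F[H-]F
Why: Standard conversion of an arylboronic acid into the bench‑stable potassium trifluoroborate with KHF2.

Step 8
Reactants: 11 [(3R,4R)‑2‑acetoxy‑4‑[4‑(benzyloxy)‑3‑methoxybenzyl]tetrahydrofuran‑3‑yl]methyl acetate; 13 potassium [4‑(benzyloxy)‑3‑methoxyphenyl]trifluoroborate
Product: 17 [(1S,2R,3R)‑7‑(benzyloxy)‑1‑[4‑(benzyloxy)‑3‑methoxyphenyl]‑3‑(hydroxymethyl)‑6‑methoxy‑1,2,3,4‑tetrahydronaphthalen‑2‑yl]methyl acetate, via oxocarbenium ion 14 (not isolated), via 2‑aryltetrahydrofuran 15 (not isolated), via ring‑opened benzylic cation 16 (not isolated)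
Conditions: 13 (1.5 equiv), BF3·OEt2 (3 equiv), CH2Cl2/MeCN, −40 °C → rt; sat. NaHCO3
Reagents that add atoms: none
Why: BF3 ionises the anomeric acetate of 11 to the oxocarbenium ion 14 and turns 13 into an aryldifluoroborane/acetoxyborate pair, from which the aryl group moves from boron to the cationic carbon by ipso substitution to give the 2‑aryltetrahydrofuran 15. On warming, the same Lewis acid opens the benzylic C–O bond of 15 to the para‑benzyloxy‑stabilised cation 16, which ring A captures through its position para to the methoxy group to give 17, the ring oxygen being released as the C‑3 CH2OH. The closest known reaction types are the BF3‑promoted coupling of potassium aryltrifluoroborates with O‑acyl acetals and the acid‑induced rearrangement of 2‑aryl‑4‑benzyltetrahydrofuran lignans (lariciresinol type) to aryltetralins, here run as one domino. The only ring closed is the carbocycle, by intramolecular Friedel–Crafts alkylation at C‑1–C‑8a, 6‑exo‑trig with respect to the quinone‑methide‑like cation. The new C‑1 centre is controlled by C‑2 and C‑3: in the chair‑like transition state both CH2O groups are equatorial and the aryl group of the planar cation takes the pseudo‑equatorial site, which should give the 1,2‑trans‑2,3‑trans (1S,2R,3R) isomer, and the configuration of the aryl‑bearing carbon of 15 is irrelevant because it is erased in 16. The step needs regioselectivity on both arenes and C‑arylation before ring opening: the C–B bond fixes the position on the pendant ring, the para‑methoxy group and the crowded site between CH2 and OMe fix it on ring A, and adding 13 at −40 °C before warming lets the arylation finish first.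

Step 9
Reactants: 17 [(1S,2R,3R)‑7‑(benzyloxy)‑1‑[4‑(benzyloxy)‑3‑methoxyphenyl]‑3‑(hydroxymethyl)‑6‑methoxy‑1,2,3,4‑tetrahydronaphthalen‑2‑yl]methyl acetate
Product: 18 [(1S,2R,3R)‑7‑hydroxy‑1‑(4‑hydroxy‑3‑methoxyphenyl)‑3‑(hydroxymethyl)‑6‑methoxy‑1,2,3,4‑tetrahydronaphthalen‑2‑yl]methyl acetate
Conditions: H2 (1 atm), 10% Pd/C, EtOAc, rt
Reagents that add atoms: none
Why: Hydrogenolysis of the two aryl benzyl ethers over Pd/C under neutral conditions should leave the acetate, the diarylmethine C–H and all three stereocentres untouched, and the neutral medium avoids acetyl migration to the free primary alcohol.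

## Compound list

1 | furan‑2(5H)‑one | O=C1OCC=C1 | starting material
2 | potassium vinyltrifluoroborate | C=C[B-](F)(F)F.[K+] | starting material
3 | (4S)‑4‑vinyldihydrofuran‑2(3H)‑one | C=C[C@H]1COC(=O)C1 | intermediate
4 | 4‑(benzyloxy)‑3‑methoxybenzyl alcohol | COc1cc(CO)ccc1OCc1ccccc1 | starting material
5 | 4‑(benzyloxy)‑3‑methoxybenzyl bromide | COc1cc(CBr)ccc1OCc1ccccc1 | intermediate
6 | (3R,4R)‑3‑[4‑(benzyloxy)‑3‑methoxybenzyl]‑4‑vinyldihydrofuran‑2(3H)‑one (trans) | C=C[C@H]1COC(=O)[C@@H]1Cc1ccc(OCc2ccccc2)c(OC)c1 | intermediate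
7 | (2R,3R)‑2‑[4‑(benzyloxy)‑3‑methoxybenzyl]‑3‑vinylbutane‑1,4‑diol | C=C[C@@H](CO)[C@H](CO)Cc1ccc(OCc2ccccc2)c(OC)c1 | intermediate
8 | (2R,3R)‑2‑[4‑(benzyloxy)‑3‑methoxybenzyl]‑3‑(hydroxymethyl)pentane‑1,4,5‑triol (C‑4 epimers; vicinal diol from dihydroxylation) | OCC(O)[C@@H](CO)[C@H](CO)Cc1ccc(OCc2ccccc2)c(OC)c1 | intermediate
9 | (2R,3R)‑3‑[4‑(benzyloxy)‑3‑methoxybenzyl]‑4‑hydroxy‑2‑(hydroxymethyl)butanal (open‑chain hydroxy aldehyde) | O=C[C@@H](CO)[C@H](CO)Cc1ccc(OCc2ccccc2)c(OC)c1 | intermediate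
10 | (3R,4R)‑4‑[4‑(benzyloxy)‑3‑methoxybenzyl]‑3‑(hydroxymethyl)tetrahydrofuran‑2‑ol (anomers; CH2OH and benzyl cis) | OC1OC[C@H](Cc2ccc(OCc3ccccc3)c(OC)c2)[C@@H]1CO | intermediate
11 | [(3R,4R)‑2‑acetoxy‑4‑[4‑(benzyloxy)‑3‑methoxybenzyl]tetrahydrofuran‑3‑yl]methyl acetate (anomers) | CC(=O)OC1OC[C@H](Cc2ccc(OCc3ccccc3)c(OC)c2)[C@@H]1COC(C)=O | intermediate
12 | [4‑(benzyloxy)‑3‑methoxyphenyl]boronic acid | COc1cc(B(O)O)ccc1OCc1ccccc1 | starting material
13 | potassium [4‑(benzyloxy)‑3‑methoxyphenyl]trifluoroborate | COc1cc([B-](F)(F)F)ccc1OCc1ccccc1.[K+] | intermediate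
14 | cyclic oxocarbenium ion of 11 (anomeric acetate lost; both stereocentres as in 11) | CC(=O)OC[C@@H]1C=[O+]C[C@@H]1Cc1ccc(OCc2ccccc2)c(OC)c1 | intermediate
15 | [(3R,4R)‑2‑[4‑(benzyloxy)‑3‑methoxyphenyl]‑4‑[4‑(benzyloxy)‑3‑methoxybenzyl]tetrahydrofuran‑3‑yl]methyl acetate (C‑2 epimers) | CC(=O)OC[C@@H]1C(c2ccc(OCc3ccccc3)c(OC)c2)OC[C@@H]1Cc1ccc(OCc2ccccc2)c(OC)c1 | intermediate
16 | ring‑opened diarylmethyl‑type benzylic cation of 15, oxygen held as the trifluoroborate alkoxide (stereocentres as in 15) | CC(=O)OC[C@H]([CH+]c1ccc(OCc2ccccc2)c(OC)c1)[C@H](CO[B-](F)(F)F)Cc1ccc(OCc2ccccc2)c(OC)c1 | intermediate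
17 | [(1S,2R,3R)‑7‑(benzyloxy)‑1‑[4‑(benzyloxy)‑3‑methoxyphenyl]‑3‑(hydroxymethyl)‑6‑methoxy‑1,2,3,4‑tetrahydronaphthalen‑2‑yl]methyl acetate | COc1cc([C@H]2c3cc(OCc4ccccc4)c(OC)cc3C[C@@H](CO)[C@@H]2COC(C)=O)ccc1OCc1ccccc1 | intermediate
18 | [(1S,2R,3R)‑7‑hydroxy‑1‑(4‑hydroxy‑3‑methoxyphenyl)‑3‑(hydroxymethyl)‑6‑methoxy‑1,2,3,4‑tetrahydronaphthalen‑2‑yl]methyl acetate | COc1cc([C@H]2c3cc(O)c(OC)cc3C[C@@H](CO)[C@@H]2COC(C)=O)ccc1O | target

## Step count and risks

Total step count: 9. Longest linear sequence: 7 steps (1, 3, 4, 5, 6, 8, 9).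

Steps most likely to fail:

1. Step 8. Aryl transfer from boron may be slower than loss of a proton from the β‑acetoxy oxocarbenium ion (enol ether formation, then loss of acetic acid or epimerisation at the future C‑2). Protodeboronation would erode the regiocontrol on the pendant ring, and ring A may capture the oxocarbenium ion prematurely. Fallback, all known chemistry, from 10: addition of the Grignard reagent of 1‑(benzyloxy)‑4‑bromo‑2‑methoxybenzene (3.5 equiv, THF, 0 °C → rt) to the lactol should give the triol (2R,3R)‑1‑[4‑(benzyloxy)‑3‑methoxyphenyl]‑3‑[4‑(benzyloxy)‑3‑methoxybenzyl]‑2‑(hydroxymethyl)butane‑1,4‑diol F1. Mild acid (CSA cat., CH2Cl2, 0 °C) should close the tetrahydrofuran by attack of the γ‑hydroxyl on the benzylic cation to give the alcohol [(3R,4R)‑2‑[4‑(benzyloxy)‑3‑methoxyphenyl]‑4‑[4‑(benzyloxy)‑3‑methoxybenzyl]tetrahydrofuran‑3‑yl]methanol F2. Acetylation (Ac2O, pyridine) gives 15 as an isolated compound, and BF3·OEt2 (CH2Cl2, 0 °C) rearranges it to the aryltetralin. The route is rejoined at 17.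

2. Step 1. Conversion or enantioselectivity of the vinyl transfer to the small, sensitive butenolide may be poor (protodeboronation of the vinylborate, ring opening or oligomerisation of the furanone). Fallback from commercial (Z)‑but‑2‑ene‑1,4‑diol: Johnson–Claisen rearrangement with triethyl orthoacetate (cat. propionic acid, 140 °C, ethanol distilled off) with lactonisation should give racemic 4‑vinyldihydrofuran‑2(3H)‑one F3. Aminolysis with (S)‑1‑phenylethylamine gives two diastereomeric hydroxy amides, from which (3S)‑3‑(hydroxymethyl)‑N‑[(1S)‑1‑phenylethyl]pent‑4‑enamide F4 is separated by crystallisation or chromatography. Acid hydrolysis (aq. H2SO4, dioxane, reflux) relactonises it. The route is rejoined at 3.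

3. Step 5. Cleavage may be incomplete or accompanied by over‑oxidation in the presence of the free 1,4‑diol and the electron‑rich arene, and the transient β‑hydroxy aldehyde may dehydrate or epimerise at its α‑carbon under the buffered conditions. Fallback from 6, with the cleavage moved to the lactone stage: ozonolysis (O3, CH2Cl2/MeOH, −78 °C; Me2S) should give (3R,4R)‑4‑[4‑(benzyloxy)‑3‑methoxybenzyl]‑5‑oxotetrahydrofuran‑3‑carbaldehyde F5, whose epimerisable centre prefers the required trans arrangement on this ring. Acetalisation (HC(OMe)3, MeOH, PPTS) gives (3R,4R)‑3‑[4‑(benzyloxy)‑3‑methoxybenzyl]‑4‑(dimethoxymethyl)dihydrofuran‑2(3H)‑one F6. LiAlH4 gives (2R,3R)‑2‑[4‑(benzyloxy)‑3‑methoxybenzyl]‑3‑(dimethoxymethyl)butane‑1,4‑diol F7, and mild aqueous acid (AcOH/H2O/THF) unmasks the aldehyde, which lactolises. The route is rejoined at 10.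

Further compounds
F1 | step 8 | (2R,3R)‑1‑[4‑(benzyloxy)‑3‑methoxyphenyl]‑3‑[4‑(benzyloxy)‑3‑methoxybenzyl]‑2‑(hydroxymethyl)butane‑1,4‑diol (C‑1 epimers) | OC(c1ccc(OCc2ccccc2)c(OC)c1)[C@@H](CO)[C@H](CO)Cc1ccc(OCc2ccccc2)c(OC)c1
F2 | step 8 | [(3R,4R)‑2‑[4‑(benzyloxy)‑3‑methoxyphenyl]‑4‑[4‑(benzyloxy)‑3‑methoxybenzyl]tetrahydrofuran‑3‑yl]methanol (C‑2 epimers) | OC[C@@H]1C(c2ccc(OCc3ccccc3)c(OC)c2)OC[C@@H]1Cc1ccc(OCc2ccccc2)c(OC)c1
F3 | step 1 | racemic 4‑vinyldihydrofuran‑2(3H)‑one | C=CC1COC(=O)C1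
F4 | step 1 | (3S)‑3‑(hydroxymethyl)‑N‑[(1S)‑1‑phenylethyl]pent‑4‑enamide | C=C[C@H](CC(=O)N[C@@H](C)c1ccccc1)CO
F5 | step 5 | (3R,4R)‑4‑[4‑(benzyloxy)‑3‑methoxybenzyl]‑5‑oxotetrahydrofuran‑3‑carbaldehyde | O=C[C@H]1COC(=O)[C@@H]1Cc1ccc(OCc2ccccc2)c(OC)c1
F6 | step 5 | (3R,4R)‑3‑[4‑(benzyloxy)‑3‑methoxybenzyl]‑4‑(dimethoxymethyl)dihydrofuran‑2(3H)‑one | COC(OC)[C@H]1COC(=O)[C@@H]1Cc1ccc(OCc2ccccc2)c(OC)c1
F7 | step 5 | (2R,3R)‑2‑[4‑(benzyloxy)‑3‑methoxybenzyl]‑3‑(dimethoxymethyl)butane‑1,4‑diol | COC(OC)[C@@H](CO)[C@H](CO)Cc1ccc(OCc2ccccc2)c(OC)c1
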